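**Retrosynthetic overview**
1. The last C–C bond is a Heck coupling of a (Z)-alkenyl iodide with an (R)-2-methyl-2-vinylchroman (phenol as TIPS ether); this builds the (1E,3Z)-diene, and fluoride then frees the phenol.
2. The pyran ring (second ring formed; the arene is bought as hydroquinone) is closed by a Pd-catalysed asymmetric allylic O-alkylation of a phenol allyl carbonate, which sets the only stereocentre.
3. The (Z)-alkenyl iodide comes from carbocupration of propyne with the 2-(2,6,6-trimethylcyclohexenyl)ethyl Grignard reagent, then iodine.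
4. The carbocycle (first ring formed) is made by a Diels–Alder reaction of the acyclic diene HOCH2CH2–C(=CMe2)–C(Me)=CH2 with phenyl vinyl sulfone as ethylene equivalent, then reductive desulfonylation; the diene comes from pent-3-yn-1-ol in two steps.
5. Enabling feature: the trimethylcyclohexene ring has its single, tetrasubstituted C=C between the chain-bearing and the methyl-bearing ring carbons, flanked by the CMe2 carbon and an allylic CH2, and lying opposite an unfunctionalised CH2–CH2 pair. This is a cyclohexene retron whose diene part is CH2=C(Me)–C(R)=CMe2 and whose dienophile part is ethylene.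

Key step: step 3

Assumption: for the (E)-trisubstituted allyl carbonate the (R,R)-DACH-phenyl Trost ligand is taken to deliver the (R)-chroman; the sense of induction of this cyclisation depends on alkene geometry and additive, so if the first run gave the antipode the (S,S)-ligand would be used with nothing else changed.

**Route**

Step 1
Reactants: 1 pent-3-yn-1-ol
Product: 3 3-iodo-4-methylpent-3-en-1-ol, via alkenylmagnesium alkoxide 2 (not isolated)
Conditions: MeMgBr (4 equiv), Fe(acac)3 (15 mol%), THF, −78 to 0 °C; then I2, THF, −78 °C to rt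
Reagents that add atoms: methylmagnesium bromide, C[Mg]Br; iodine, II
Why: Alkoxide-directed iron-catalysed syn-carbomagnesiation of a homopropargylic alcohol should deliver methyl to the distal alkyne carbon and magnesium to the proximal one (five-membered chelate), no alkene geometry being at stake because the new terminus carries two methyl groups, and iodinolysis of the alkenyl Grignard then gives the tetrasubstituted iodide.

Step 2
Reactants: 3 3-iodo-4-methylpent-3-en-1-ol; 4 4,4,5,5-tetramethyl-2-(prop-1-en-2-yl)-1,3,2-dioxaborolane (isopropenylboronic acid pinacol ester)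
Product: 5 4-methyl-3-(prop-1-en-2-yl)pent-3-en-1-ol
Conditions: Pd(OAc)2 (5 mol%), SPhos (10 mol%), K3PO4, THF/H2O, 60 °C
Reagents that add atoms: none
Why: Suzuki–Miyaura coupling of an alkenyl iodide with an alkenylboronate, in which the bulky biarylphosphine should cope with the tetrasubstituted iodide and the free hydroxyl is tolerated.

Step 3
Reactants: 5 4-methyl-3-(prop-1-en-2-yl)pent-3-en-1-ol; 6 phenyl vinyl sulfone
Product: 7 2-[2,6,6-trimethyl-5-(phenylsulfonyl)cyclohex-1-en-1-yl]ethan-1-ol (racemic)
Conditions: 6 (2 equiv), BHT (cat.), toluene, sealed tube, 140 °C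
Reagents that add atoms: none
Why: Thermal, concerted but asynchronous [4+2] cycloaddition (Diels–Alder reaction with phenyl vinyl sulfone as the classical ethylene equivalent): the unsubstituted CH2 terminus of the diene bonds to the β-carbon of the sulfone while the Me2C= terminus bonds to the sulfonyl-bearing carbon, so both ring C–C bonds and the six-membered carbocycle form in one suprafacial six-electron closure from two acyclic partners. The closest precedent is the cycloaddition of dienes with a 1,1-disubstituted terminus, such as 2,4-dimethylpenta-1,3-diene and 1-vinyl-2,6,6-trimethylcyclohexene, with activated dienophiles, which likewise creates a quaternary ring carbon. The former central bond of the diene becomes the tetrasubstituted ring alkene exactly where the target has it, and the gem-dimethyl carbon, the ring methyl and the side chain are placed by the diene alone, so no positional selectivity has to be won. The single new stereocentre (the sulfonyl carbon) forms as a racemate under no control, and the regiochemistry (5-sulfonyl expected from the larger HOMO coefficient at the CH2 terminus; any 4-sulfonyl isomer would be carried along) is immaterial because step 4 removes the sulfone. What the step needs is reactivity and periselectivity: the 2,3-disubstitution destabilises the s-trans conformer and keeps the diene cisoid, the [1,5]-hydrogen shift open to the inside methyl group is degenerate for this diene, and BHT suppresses radical polymerisation of the sulfone.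

Step 4
Reactants: 7 2-[2,6,6-trimethyl-5-(phenylsulfonyl)cyclohex-1-en-1-yl]ethan-1-ol
Product: 8 2-(2,6,6-trimethylcyclohex-1-en-1-yl)ethan-1-ol
Conditions: 6% Na(Hg), Na2HPO4, MeOH/THF, −20 °C to rt
Reagents that add atoms: none
Why: Reductive desulfonylation of an alkyl aryl sulfone by electron transfer should replace C–S by C–H while the isolated tetrasubstituted alkene and the alcohol stay inert, and it erases the only stereocentre of 7 and the difference between sulfone regioisomers.

Step 5
Reactants: 8 2-(2,6,6-trimethylcyclohex-1-en-1-yl)ethan-1-ol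
Product: 9 2-(2-bromoethyl)-1,3,3-trimethylcyclohex-1-ene
Conditions: CBr4, PPh3, CH2Cl2, 0 °C
Reagents that add atoms: carbon tetrabromide, BrC(Br)(Br)Br
Why: Appel bromination proceeds by SN2 displacement on the primary alkoxyphosphonium ion under neutral conditions, so no cation forms that the homoallylic ring alkene could trap.

Step 6
Reactants: 9 2-(2-bromoethyl)-1,3,3-trimethylcyclohex-1-ene; 10 propyne
Product: 13 2-[(3Z)-4-iodo-3-methylbut-3-en-1-yl]-1,3,3-trimethylcyclohex-1-ene, via alkylmagnesium bromide 11 (not isolated), via (Z)-alkenylcopper 12 (not isolated)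
Conditions: Mg, Et2O, reflux; CuBr·SMe2, Et2O/Me2S, −45 °C; propyne, −25 °C; I2, THF, −50 to 0 °C
Reagents that add atoms: iodine, II
Why: Normant carbocupration adds the alkyl group and copper syn across propyne with the alkyl group on the internal carbon, and iodinolysis with retention should therefore give the iodide with iodine cis to the chain, which is the (Z)-trisubstituted geometry of the target.

Step 7
Reactants: 14 hydroquinone
Product: 15 4-[(triisopropylsilyl)oxy]phenol
Conditions: TIPSCl (1 equiv), 14 (3 equiv), imidazole, DMF, 0 °C to rt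
Reagents that add atoms: chlorotriisopropylsilane, CC(C)[Si](Cl)(C(C)C)C(C)C
Why: Silylation of a symmetrical diphenol with the diol in excess favours the mono-ether, and the excess hydroquinone is washed out with water.

Step 8
Reactants: 15 4-[(triisopropylsilyl)oxy]phenol
Product: 16 2-iodo-4-[(triisopropylsilyl)oxy]phenol
Conditions: NIS (1.05 equiv), TFA (cat.), MeCN, 0 °C to rt
Reagents that add atoms: N-iodosuccinimide, O=C1CCC(=O)N1I
Why: Electrophilic aromatic iodination should go ortho to the free hydroxyl, the stronger and less hindered activating group, since the para position is blocked.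

Step 9
Reactants: 17 (2E)-3-methylpent-2-en-4-yn-1-ol
Product: 18 (2E)-3-methylpenta-2,4-dien-1-ol
Conditions: H2 (1 atm), Pd/CaCO3 poisoned with Pb(OAc)2 (Lindlar catalyst), quinoline, EtOAc, rt, stopped after 1 equiv of H2
Reagents that add atoms: none
Why: Lindlar semihydrogenation reduces the terminal alkyne to the vinyl group and leaves the trisubstituted (E)-alkene untouched.

Step 10
Reactants: 18 (2E)-3-methylpenta-2,4-dien-1-ol; 16 2-iodo-4-[(triisopropylsilyl)oxy]phenol
Product: 20 2-[(3E)-5-hydroxy-3-methylpent-3-en-1-yl]-4-[(triisopropylsilyl)oxy]phenol, via B-alkyl-9-BBN borinate adduct 19 (not isolated)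
Conditions: 9-BBN-H (2.2 equiv), THF, 0 °C to rt; then 16, PdCl2(dppf) (5 mol%), 3 M aq K3PO4, DMF, 60 °C
Reagents that add atoms: none
Why: 9-BBN hydroborates only the monosubstituted vinyl group of the diene (boron on the terminal carbon, the trisubstituted alkene being too hindered), and B-alkyl Suzuki–Miyaura coupling with the aryl iodide then forms the aryl–CH2 bond with the (E)-geometry of 18 carried through.

Step 11
Reactants: 20 2-[(3E)-5-hydroxy-3-methylpent-3-en-1-yl]-4-[(triisopropylsilyl)oxy]phenol
Product: 21 methyl (2E)-5-{2-hydroxy-5-[(triisopropylsilyl)oxy]phenyl}-3-methylpent-2-en-1-yl carbonate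
Conditions: ClCO2Me (1.1 equiv), pyridine, CH2Cl2, −20 to 0 °C
Reagents that add atoms: methyl chloroformate, COC(Cl)=O
Why: Under weak-base acylation conditions the primary allylic alcohol is far more nucleophilic than the neutral, ortho-substituted phenol, so the carbonate should form chemoselectively on the aliphatic oxygen.

Step 12
Reactants: 21 methyl (2E)-5-{2-hydroxy-5-[(triisopropylsilyl)oxy]phenyl}-3-methylpent-2-en-1-yl carbonate
Product: 22 triisopropyl{[(2R)-2-methyl-2-vinyl-3,4-dihydro-2H-chromen-6-yl]oxy}silane
Conditions: Pd2(dba)3·CHCl3 (2 mol%), (R,R)-DACH-phenyl Trost ligand (6 mol%), AcOH (1 equiv), CH2Cl2, rt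
Reagents that add atoms: none
Why: Trost asymmetric allylic alkylation in its intramolecular O-alkylation form: ionisation of the carbonate gives a π-allylpalladium complex, and the phenol closes the six-membered pyran ring by attack at the more substituted allyl terminus, the chiral pocket of the ligand selecting the face and so setting the quaternary C2 as (R).

Step 13
Reactants: 13 2-[(3Z)-4-iodo-3-methylbut-3-en-1-yl]-1,3,3-trimethylcyclohex-1-ene; 22 triisopropyl{[(2R)-2-methyl-2-vinyl-3,4-dihydro-2H-chromen-6-yl]oxy}silane
Product: 23 triisopropyl({(2R)-2-methyl-2-[(1E,3Z)-4-methyl-6-(2,6,6-trimethylcyclohex-1-en-1-yl)hexa-1,3-dien-1-yl]-3,4-dihydro-2H-chromen-6-yl}oxy)silane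
Conditions: Pd(OAc)2 (10 mol%), Ag2CO3 (1.2 equiv), DMF, 50 °C, dark
Reagents that add atoms: none
Why: Heck reaction under silver-assisted ligand-free (Jeffery-type) conditions: oxidative addition keeps the (Z)-geometry of the iodide, insertion places the alkenyl group on the terminal carbon of the vinyl group, and syn β-hydride elimination can only occur away from the quaternary C2 to give the (E)-alkene, while silver carbonate removes iodide and acid so that palladium hydride should not re-add; the stereocentre is not involved.

Step 14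
Reactants: 23 triisopropyl({(2R)-2-methyl-2-[(1E,3Z)-4-methyl-6-(2,6,6-trimethylcyclohex-1-en-1-yl)hexa-1,3-dien-1-yl]-3,4-dihydro-2H-chromen-6-yl}oxy)silane
Product: 24 (2R)-2-methyl-2-[(1E,3Z)-4-methyl-6-(2,6,6-trimethylcyclohex-1-en-1-yl)hexa-1,3-dien-1-yl]-3,4-dihydro-2H-chromen-6-ol
Conditions: TBAF, AcOH (1 equiv each), THF, 0 °C, degassed
Reagents that add atoms: none
Why: Fluoride-mediated cleavage of the aryl silyl ether is fast at 0 °C, and the acetic acid buffer keeps the electron-rich phenoxide, the diene and the tertiary allylic ether out of harm.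

**Compound list**
1 | pent-3-yn-1-ol | CC#CCCO | starting material
2 | bromomagnesium 3-(bromomagnesio)-4-methylpent-3-en-1-olate (not isolated) | CC(C)=C([Mg]Br)CCO[Mg]Br | intermediate
3 | 3-iodo-4-methylpent-3-en-1-ol | CC(C)=C(I)CCO | intermediate
4 | 4,4,5,5-tetramethyl-2-(prop-1-en-2-yl)-1,3,2-dioxaborolane | CC(=C)B1OC(C)(C)C(C)(C)O1 | starting material
5 | 4-methyl-3-(prop-1-en-2-yl)pent-3-en-1-ol | CC(C)=C(CCO)C(C)=C | intermediate
6 | phenyl vinyl sulfone | C=CS(=O)(=O)c1ccccc1 | starting material
7 | 2-[2,6,6-trimethyl-5-(phenylsulfonyl)cyclohex-1-en-1-yl]ethan-1-ol (racemic) | CC1=C(CCO)C(C)(C)C(CC1)S(=O)(=O)c1ccccc1 | intermediate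
8 | 2-(2,6,6-trimethylcyclohex-1-en-1-yl)ethan-1-ol | CC1=C(CCO)C(C)(C)CCC1 | intermediate
9 | 2-(2-bromoethyl)-1,3,3-trimethylcyclohex-1-ene | CC1=C(CCBr)C(C)(C)CCC1 | intermediate
10 | propyne | CC#C | starting material
11 | [2-(2,6,6-trimethylcyclohex-1-en-1-yl)ethyl]magnesium bromide (not isolated) | CC1=C(CC[Mg]Br)C(C)(C)CCC1 | intermediate
12 | [(1Z)-2-methyl-4-(2,6,6-trimethylcyclohex-1-en-1-yl)but-1-en-1-yl]copper, as its MgBr2 complex (not isolated) | CC1=C(CC/C(C)=C\[Cu])C(C)(C)CCC1 | intermediate
13 | 2-[(3Z)-4-iodo-3-methylbut-3-en-1-yl]-1,3,3-trimethylcyclohex-1-ene | CC1=C(CC/C(C)=C\I)C(C)(C)CCC1 | intermediate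
14 | hydroquinone | Oc1ccc(O)cc1 | starting material
15 | 4-[(triisopropylsilyl)oxy]phenol | CC(C)[Si](Oc1ccc(O)cc1)(C(C)C)C(C)C | intermediate
16 | 2-iodo-4-[(triisopropylsilyl)oxy]phenol | CC(C)[Si](Oc1ccc(O)c(I)c1)(C(C)C)C(C)C | intermediate
17 | (2E)-3-methylpent-2-en-4-yn-1-ol | OC/C=C(\C)C#C | starting material
18 | (2E)-3-methylpenta-2,4-dien-1-ol | OC/C=C(\C)C=C | intermediate
19 | 9-[(3E)-5-(9-borabicyclo[3.3.1]nonan-9-yloxy)-3-methylpent-3-en-1-yl]-9-borabicyclo[3.3.1]nonane (not isolated) | C(C/C(C)=C/COB1C2CCCC1CCC2)B1C2CCCC1CCC2 | intermediate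
20 | 2-[(3E)-5-hydroxy-3-methylpent-3-en-1-yl]-4-[(triisopropylsilyl)oxy]phenol | OC/C=C(\C)CCc1cc(O[Si](C(C)C)(C(C)C)C(C)C)ccc1O | intermediate
21 | methyl (2E)-5-{2-hydroxy-5-[(triisopropylsilyl)oxy]phenyl}-3-methylpent-2-en-1-yl carbonate | COC(=O)OC/C=C(\C)CCc1cc(O[Si](C(C)C)(C(C)C)C(C)C)ccc1O | intermediate
22 | triisopropyl{[(2R)-2-methyl-2-vinyl-3,4-dihydro-2H-chromen-6-yl]oxy}silane | C=C[C@@]1(C)CCc2cc(O[Si](C(C)C)(C(C)C)C(C)C)ccc2O1 | intermediate
23 | triisopropyl({(2R)-2-methyl-2-[(1E,3Z)-4-methyl-6-(2,6,6-trimethylcyclohex-1-en-1-yl)hexa-1,3-dien-1-yl]-3,4-dihydro-2H-chromen-6-yl}oxy)silane | CC1=C(CC/C(C)=C\C=C\[C@@]2(C)CCc3cc(O[Si](C(C)C)(C(C)C)C(C)C)ccc3O2)C(C)(C)CCC1 | intermediate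
24 | (2R)-2-methyl-2-[(1E,3Z)-4-methyl-6-(2,6,6-trimethylcyclohex-1-en-1-yl)hexa-1,3-dien-1-yl]-3,4-dihydro-2H-chromen-6-ol | CC1=C(CC/C(C)=C\C=C\[C@@]2(C)CCc3cc(O)ccc3O2)C(C)(C)CCC1 | target

**Step count**
Total: 14 steps. Longest linear sequence: 8 steps (steps 1–6, 13, 14).

**Steps most likely to fail**

Step 3 (key step). The cycloaddition may be too slow for the crowded, twisted diene at temperatures the sulfone tolerates, so that polymerisation of the dienophile and thermal loss of the diene outrun ring formation. The fallback sets out from 5 and keeps the same [4+2] ring construction but changes the ethylene equivalent and the way it is removed. The far more electrophilic nitroethylene (freshly distilled from 2-nitroethanol and phthalic anhydride; CH2Cl2, BHT, 0 °C to rt) would give 2-(2,6,6-trimethyl-5-nitrocyclohex-1-en-1-yl)ethan-1-ol F1. Its secondary nitro group would then be removed by radical denitration (Bu3SnH, AIBN, toluene, 110 °C), and the sequence comes back to the route at 8.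

Step 13. Re-addition of palladium hydride to the product diene, or ionisation of the tertiary allylic aryl ether by zerovalent palladium, may scramble the (Z)-alkene or open the pyran ring, and insertion into the neopentyl-like vinyl group may stall. The fallback sets out from 22 and replaces the Heck reaction by a stereoretentive sp2–sp2 cross-coupling. Oxidative cleavage of the vinyl group (OsO4 cat., NaIO4, 2,6-lutidine, dioxane/H2O) would give (2R)-2-methyl-6-[(triisopropylsilyl)oxy]-3,4-dihydro-2H-chromene-2-carbaldehyde F2. Boron-Wittig olefination (CH2(Bpin)2, LiTMP, THF, −78 °C to rt) would give 4,4,5,5-tetramethyl-2-[(E)-2-{(2R)-2-methyl-6-[(triisopropylsilyl)oxy]-3,4-dihydro-2H-chromen-2-yl}ethenyl]-1,3,2-dioxaborolane F3. Suzuki–Miyaura coupling of this boronate with 13 (PdCl2(dppf), aq K3PO4, THF, rt) comes back to the route at 23.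

Step 1. The carbometalation may stall or place the methyl group on the wrong alkyne carbon, or the alkenylmagnesium species may be protonated before iodinolysis. The fallback sets out from 4 and builds the diene by cross-coupling and alkylation instead. Selective mono-Suzuki–Miyaura coupling of 4 with 1,1-dibromo-2-methylprop-1-ene (Pd2(dba)3, tri(2-furyl)phosphine, aq K3PO4, THF) would give 3-bromo-2,4-dimethylpenta-1,3-diene F4. Bromine–lithium exchange (tBuLi, Et2O, −78 °C) would give (2,4-dimethylpenta-1,3-dien-3-yl)lithium F5, which would open oxirane (BF3·OEt2, −78 °C) and come back to the route at 5, bypassing steps 1 and 2.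

**Further compounds**
F1 | step 3 | 2-(2,6,6-trimethyl-5-nitrocyclohex-1-en-1-yl)ethan-1-ol | OCCC1=C(C)CCC([N+](=O)[O-])C1(C)C
F2 | step 13 | (2R)-2-methyl-6-[(triisopropylsilyl)oxy]-3,4-dihydro-2H-chromene-2-carbaldehyde | O=C[C@@]1(C)CCc2cc(O[Si](C(C)C)(C(C)C)C(C)C)ccc2O1
F3 | step 13 | 4,4,5,5-tetramethyl-2-[(E)-2-{(2R)-2-methyl-6-[(triisopropylsilyl)oxy]-3,4-dihydro-2H-chromen-2-yl}ethenyl]-1,3,2-dioxaborolane | CC1(C)OB(/C=C/[C@@]2(C)CCc3cc(O[Si](C(C)C)(C(C)C)C(C)C)ccc3O2)OC1(C)C
F4 | step 1 | 3-bromo-2,4-dimethylpenta-1,3-diene | CC(C)=C(Br)C(C)=C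
F5 | step 1 | (2,4-dimethylpenta-1,3-dien-3-yl)lithium | CC(C)=C([Li])C(C)=C
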